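**Plan**

1. Retrosynthesis first removes the two aryl benzyl ethers and cuts the C2–acetyl bond of the trione ring (late C-acylation). The benzylfilicinic acid that remains is the hydrolysis product of a 4-benzyl-3,5-diethoxy-6,6-dimethylcyclohexa-2,4-dien-1-one.
2. Enabling feature: in the trione ring C4 is quaternary (two methyl groups) and sits between the oxygen-bearing C3 and C5, with the third oxygen on C1. Such a ring cannot tautomerise to a phenol, so it is what a dienylketene 6π ring closure leaves behind.
3. The dienone ring is cut at C1–C6 and C2–C3 (target numbering), lifting out C1 and C2 as ethoxyacetylene and leaving a 2-benzyl-3-ethoxy-4,4-dimethylcyclobutenone. That four-membered ring is cut to dimethylketene and an ArCH2–C≡C–OEt ynol ether, whose CH2–C(sp) bond goes back to a benzylic bromide and ethoxyethynylzinc chloride.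
4. Forward: the aromatic piece is made from 2',6'-dihydroxy-4'-methoxyacetophenone (formylation, benzylation, reduction, bromination) and joined to the C2 unit. The four-membered ring is then closed by [2+2], the six-membered ring arises by alkyne insertion, and hydrolysis, C-acetylation and hydrogenolysis finish the route.
5. Stereochemistry: the target has no stereocentre and no stereogenic double bond, so nothing has to be controlled. The only stereocentre on the way is a transient racemic one inside the key cascade.

Key step: step 7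

Assumption: the target is an achiral acyl trione drawn as one of several rapidly interconverting enol tautomers; all trione intermediates are drawn in the matching tautomer.

**Route**

Step 1
Reactants: 1 2',6'-dihydroxy-4'-methoxyacetophenone
Product: 3 3-acetyl-2,4-dihydroxy-6-methoxybenzaldehyde, via chloro(methoxy)methyl arene 2 (not isolated)
Conditions: Cl2CHOMe (1.3 equiv), TiCl4 (3.5 equiv), CH2Cl2, 0 °C to rt; then ice/1 M HCl
Reagents that add atoms: dichloromethyl methyl ether, COC(Cl)Cl; water, O
Why: Rieche formylation: the TiCl4-activated α-chloro ether attacks the only kind of free ring position (C3 and C5 are equivalent, each ortho to one OH and para to the other), the new electron-withdrawing substituent should hold the reaction at monosubstitution, and aqueous work-up hydrolyses α-chloro ether 2 to the aldehyde.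

Step 2
Reactants: 3 3-acetyl-2,4-dihydroxy-6-methoxybenzaldehyde
Product: 4 3-acetyl-2,4-bis(benzyloxy)-6-methoxybenzaldehyde
Conditions: BnBr (2.5 equiv), K2CO3 (4 equiv), DMF, 60 °C
Reagents that add atoms: benzyl bromide, BrCc1ccccc1
Why: Williamson etherification of both hydrogen-bonded phenols in warm DMF; benzyl ethers are chosen because they should survive the organozinc, ketene, thermal and aqueous acid steps and leave at the end under neutral hydrogenolysis.

Step 3
Reactants: 4 3-acetyl-2,4-bis(benzyloxy)-6-methoxybenzaldehyde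
Product: 5 1-[2,6-bis(benzyloxy)-3-(hydroxymethyl)-4-methoxyphenyl]ethan-1-one
Conditions: NaBH4 (0.5 equiv), THF/MeOH, −10 to 0 °C
Reagents that add atoms: none
Why: Chemoselective borohydride reduction: the aldehyde should be reduced far faster than the methyl ketone, which is flanked by two ortho benzyloxy groups and twisted out of conjugation.

Step 4
Reactants: 5 1-[2,6-bis(benzyloxy)-3-(hydroxymethyl)-4-methoxyphenyl]ethan-1-one
Product: 6 1-[2,6-bis(benzyloxy)-3-(bromomethyl)-4-methoxyphenyl]ethan-1-one
Conditions: CBr4, PPh3, CH2Cl2, 0 °C; short silica plug, used at once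
Reagents that add atoms: carbon tetrabromide, BrC(Br)(Br)Br
Why: Appel bromination converts the primary benzylic alcohol to the bromide under neutral conditions, avoiding acid that could ionise this electron-rich benzylic position.

Step 5
Reactants: 6 1-[2,6-bis(benzyloxy)-3-(bromomethyl)-4-methoxyphenyl]ethan-1-one; 7 ethoxyacetylene
Product: 10 1-[2,6-bis(benzyloxy)-3-(3-ethoxyprop-2-yn-1-yl)-4-methoxyphenyl]ethan-1-one, via lithium ethoxyacetylide 8 (not isolated), via ethoxyethynylzinc chloride 9 (not isolated)
Conditions: 7, n-BuLi, THF, −78 °C; ZnCl2, −78 to 0 °C; then 6, PdCl2(DPEphos) (5 mol %), THF, rt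
Reagents that add atoms: none
Why: Negishi coupling of a benzylic bromide with an alkynylzinc chloride forms the CH2–C(sp) bond, and the weakly basic zinc acetylide should neither add to nor enolise the hindered aryl methyl ketone.

Step 6
Reactants: 10 1-[2,6-bis(benzyloxy)-3-(3-ethoxyprop-2-yn-1-yl)-4-methoxyphenyl]ethan-1-one; 11 isobutyryl chloride
Product: 13 2-[[3-acetyl-2,4-bis(benzyloxy)-6-methoxyphenyl]methyl]-3-ethoxy-4,4-dimethylcyclobut-2-en-1-one, via dimethylketene 12 (not isolated)
Conditions: 11 (3 equiv, slow addition), Et3N (3.5 equiv), MeCN, rt to 50 °C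
Reagents that add atoms: none
Why: Ketene–ynol ether [2+2] cycloaddition: dimethylketene generated in situ by dehydrochlorination bonds through its carbonyl carbon to the nucleophilic benzyl-bearing alkyne carbon, so the ethoxy group ends on C3 and the gem-dimethyl carbon becomes C4 of the cyclobutenone.

Step 7
Reactants: 13 2-[[3-acetyl-2,4-bis(benzyloxy)-6-methoxyphenyl]methyl]-3-ethoxy-4,4-dimethylcyclobut-2-en-1-one; 7 ethoxyacetylene
Product: 17 4-[[3-acetyl-2,4-bis(benzyloxy)-6-methoxyphenyl]methyl]-3,5-diethoxy-6,6-dimethylcyclohexa-2,4-dien-1-one, via vinylketene 14 (not isolated), via vinylcyclobutenone 15 (not isolated), via dienylketene 16 (not isolated)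
Conditions: 7 (5 equiv, in two portions), toluene, sealed tube, 80 to 110 °C
Reagents that add atoms: none
Why: Heating should open cyclobutenone 13 by 4π electrocyclic cleavage of its C1–C4 bond to vinylketene 14 (the two methyl groups on the rotating terminus are identical, so torquoselectivity does not matter), whose ketene C=C adds ethoxyacetylene in a [2+2] to give 4-vinylcyclobutenone 15, which opens again to dienylketene 16. The six-membered ring then closes by thermal 6π disrotatory electrocyclization, the ketene carbon bonding to the dimethyl-substituted terminus, so that the carbocycle of the trione appears as its bis(ethyl enol ether). The closest known reaction is the Danheiser benzannulation of cyclobutenones with alkoxy- and siloxyalkynes, which is precedented for 3-oxygenated cyclobutenones but only thinly for 4,4-disubstituted ones; here the quaternary C6 cannot lose a proton, so the sequence stops at the cyclohexa-2,4-dienone instead of a phenol. Product 17 has no stereocentre; the quaternary centre of 15 forms racemic and is erased on ring opening, and because that opening is reversible both geometries of 16 should drain through the one with the ketenyl and alkenyl groups cis. The step needs regioselectivity in the ketene–alkyne [2+2], which polarity secures: the nucleophilic unsubstituted carbon of the ynol ether attacks the electrophilic ketene carbonyl carbon, placing the ring C–H between the carbonyl and an ethoxy-bearing carbon and leaving the benzyl-bearing carbon flanked by two C–OEt carbons. It also needs bimolecular capture of 14 to outrun its 1,5-hydrogen shift and dimerisation, which is why the alkyne is used in excess.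

Step 8
Reactants: 17 4-[[3-acetyl-2,4-bis(benzyloxy)-6-methoxyphenyl]methyl]-3,5-diethoxy-6,6-dimethylcyclohexa-2,4-dien-1-one
Product: 18 2-[[3-acetyl-2,4-bis(benzyloxy)-6-methoxyphenyl]methyl]-3,5-dihydroxy-4,4-dimethylcyclohexa-2,5-dien-1-one
Conditions: 2 M aq HCl, THF, rt to 45 °C
Reagents that add atoms: water, O
Why: Acid hydrolysis of vinylogous ester enol ethers: O-protonation of the dienone gives an alkoxy-stabilised pentadienyl cation that takes up water and loses ethanol, twice over, while aryl benzyl ethers and the aryl ketone are inert to dilute aqueous acid.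

Step 9
Reactants: 18 2-[[3-acetyl-2,4-bis(benzyloxy)-6-methoxyphenyl]methyl]-3,5-dihydroxy-4,4-dimethylcyclohexa-2,5-dien-1-one
Product: 20 2-acetyl-6-[[3-acetyl-2,4-bis(benzyloxy)-6-methoxyphenyl]methyl]-3,5-dihydroxy-4,4-dimethylcyclohexa-2,5-dien-1-one, via enol acetate 19 (not isolated)
Conditions: AcCl (1.1 equiv), Et3N (2.5 equiv), CH2Cl2, 0 °C; then DMAP (0.3 equiv), rt; 1 M HCl wash
Reagents that add atoms: acetyl chloride, CC(Cl)=O
Why: O-acylation of the cyclic triketone enol followed by DMAP-mediated O-to-C acyl migration, the standard entry to 2-acyl-1,3-diones; the acetylpyridinium/enolate pair should recombine at the only unsubstituted ring carbon because only there can the product enolise to the hydrogen-bonded acyl trione, whereas acylation at the benzyl-bearing carbon is reversible (positional isomers of enol acetate 19 converge).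

Step 10
Reactants: 20 2-acetyl-6-[[3-acetyl-2,4-bis(benzyloxy)-6-methoxyphenyl]methyl]-3,5-dihydroxy-4,4-dimethylcyclohexa-2,5-dien-1-one
Product: 21 2-acetyl-6-[(3-acetyl-2,4-dihydroxy-6-methoxyphenyl)methyl]-3,5-dihydroxy-4,4-dimethylcyclohexa-2,5-dien-1-one (CNP0224819.0)
Conditions: H2 (1 atm), 10% Pd/C, EtOAc, rt
Reagents that add atoms: none
Why: Hydrogenolysis of the aryl benzyl ethers under neutral conditions frees both phenols; the chelated aryl ketone, the tetrasubstituted enol double bonds and the benzylic C–C bridge should not be reduced at 1 atm and room temperature.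

**Compound list**

1 | 2',6'-dihydroxy-4'-methoxyacetophenone | COc1cc(O)c(C(C)=O)c(O)c1 | starting material
2 | 1-[3-[chloro(methoxy)methyl]-2,6-dihydroxy-4-methoxyphenyl]ethan-1-one | COc1cc(O)c(C(C)=O)c(O)c1C(Cl)OC | intermediate
3 | 3-acetyl-2,4-dihydroxy-6-methoxybenzaldehyde | COc1cc(O)c(C(C)=O)c(O)c1C=O | intermediate
4 | 3-acetyl-2,4-bis(benzyloxy)-6-methoxybenzaldehyde | COc1cc(OCc2ccccc2)c(C(C)=O)c(OCc2ccccc2)c1C=O | intermediate
5 | 1-[2,6-bis(benzyloxy)-3-(hydroxymethyl)-4-methoxyphenyl]ethan-1-one | COc1cc(OCc2ccccc2)c(C(C)=O)c(OCc2ccccc2)c1CO | intermediate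
6 | 1-[2,6-bis(benzyloxy)-3-(bromomethyl)-4-methoxyphenyl]ethan-1-one | COc1cc(OCc2ccccc2)c(C(C)=O)c(OCc2ccccc2)c1CBr | intermediate
7 | ethoxyacetylene (ethoxyethyne) | C#COCC | starting material
8 | lithium ethoxyacetylide | [Li]C#COCC | intermediate
9 | ethoxyethynylzinc chloride | CCOC#C[Zn]Cl | intermediate
10 | 1-[2,6-bis(benzyloxy)-3-(3-ethoxyprop-2-yn-1-yl)-4-methoxyphenyl]ethan-1-one | COc1cc(OCc2ccccc2)c(C(C)=O)c(OCc2ccccc2)c1CC#COCC | intermediate
11 | isobutyryl chloride (2-methylpropanoyl chloride) | CC(C)C(Cl)=O | starting material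
12 | dimethylketene | CC(C)=C=O | intermediate
13 | 2-[[3-acetyl-2,4-bis(benzyloxy)-6-methoxyphenyl]methyl]-3-ethoxy-4,4-dimethylcyclobut-2-en-1-one | COc1cc(OCc2ccccc2)c(C(C)=O)c(OCc2ccccc2)c1CC1=C(OCC)C(C)(C)C1=O | intermediate
14 | 2-[[3-acetyl-2,4-bis(benzyloxy)-6-methoxyphenyl]methyl]-3-ethoxy-4-methylpenta-1,3-dien-1-one (vinylketene) | COc1cc(OCc2ccccc2)c(C(C)=O)c(OCc2ccccc2)c1CC(=C=O)C(OCC)=C(C)C | intermediate
15 | 4-[[3-acetyl-2,4-bis(benzyloxy)-6-methoxyphenyl]methyl]-3-ethoxy-4-(1-ethoxy-2-methylprop-1-en-1-yl)cyclobut-2-en-1-one (racemic, transient) | COc1cc(OCc2ccccc2)c(C(C)=O)c(OCc2ccccc2)c1CC1(C(OCC)=C(C)C)C(OCC)=CC1=O | intermediate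
16 | (3E)-4-[[3-acetyl-2,4-bis(benzyloxy)-6-methoxyphenyl]methyl]-3,5-diethoxy-6-methylhepta-1,3,5-trien-1-one (dienylketene, ketenyl cis to the alkenyl group) | COc1cc(OCc2ccccc2)c(C(C)=O)c(OCc2ccccc2)c1C/C(C(OCC)=C(C)C)=C(OCC)/C=C=O | intermediate
17 | 4-[[3-acetyl-2,4-bis(benzyloxy)-6-methoxyphenyl]methyl]-3,5-diethoxy-6,6-dimethylcyclohexa-2,4-dien-1-one | COc1cc(OCc2ccccc2)c(C(C)=O)c(OCc2ccccc2)c1CC1=C(OCC)C(C)(C)C(=O)C=C1OCC | intermediate
18 | 2-[[3-acetyl-2,4-bis(benzyloxy)-6-methoxyphenyl]methyl]-3,5-dihydroxy-4,4-dimethylcyclohexa-2,5-dien-1-one | COc1cc(OCc2ccccc2)c(C(C)=O)c(OCc2ccccc2)c1CC1=C(O)C(C)(C)C(O)=CC1=O | intermediate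
19 | 4-[[3-acetyl-2,4-bis(benzyloxy)-6-methoxyphenyl]methyl]-5-hydroxy-6,6-dimethyl-3-oxocyclohexa-1,4-dien-1-yl acetate (one positional isomer of the enol acetate) | COc1cc(OCc2ccccc2)c(C(C)=O)c(OCc2ccccc2)c1CC1=C(O)C(C)(C)C(OC(C)=O)=CC1=O | intermediate
20 | 2-acetyl-6-[[3-acetyl-2,4-bis(benzyloxy)-6-methoxyphenyl]methyl]-3,5-dihydroxy-4,4-dimethylcyclohexa-2,5-dien-1-one | COc1cc(OCc2ccccc2)c(C(C)=O)c(OCc2ccccc2)c1CC1=C(O)C(C)(C)C(O)=C(C(C)=O)C1=O | intermediate
21 | 2-acetyl-6-[(3-acetyl-2,4-dihydroxy-6-methoxyphenyl)methyl]-3,5-dihydroxy-4,4-dimethylcyclohexa-2,5-dien-1-one (CNP0224819.0) | COc1cc(O)c(C(C)=O)c(O)c1CC1=C(O)C(C)(C)C(O)=C(C(C)=O)C1=O | target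

**Step count**

Total steps: 10. Longest linear sequence: 10 steps (1 to 21).

**Steps most likely to fail**

Step 7. The 3-alkoxy-4,4-dimethylcyclobutenone may open only at temperatures where ethoxyacetylene loses ethylene, and vinylketene 14 may escape by 1,5-hydrogen shift from a methyl group before the alkyne captures it. The fallback gives up the ring construction and joins two preformed rings, setting out from bromide 6 and coming back at 20. 2,4,6-Trihydroxyacetophenone is geminally C-methylated (NaOMe, MeI, MeOH) to acetylfilicinic acid F1. Its sodium enolate (NaH, THF, 0 °C to rt) is then C-benzylated by 6 at the single free ring carbon to give 20, and any O-benzylated vinylogous ester is returned to F1 by a dilute acid wash. Only step 10 remains.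

Step 5. The trioxygenated benzylic bromide may ionise and alkylate the free aromatic position of a second molecule, homocouple under palladium, or give a propargylic ynol ether that isomerises to an allenyl ether. The fallback reverses the polarity and builds the four-membered ring first, setting out from 6 and coming back at 13. Dimethylketene (from 11 and Et3N) is added to ethoxyacetylene 7 itself to give 3-ethoxy-4,4-dimethylcyclobut-2-en-1-one F2. NBS in CH2Cl2 brominates its nucleophilic C2 to 2-bromo-3-ethoxy-4,4-dimethylcyclobut-2-en-1-one F3. Bromide 6 is converted with zinc dust and LiCl in THF into the benzylic zinc bromide F4, and Negishi coupling of F4 with F3 (Pd(OAc)2, SPhos, THF, rt) gives 13. This detour also bypasses ynol ether 10 and step 6.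

Step 9. Acyl transfer may stall at the enol acetates, over-acylate the product enol, or be misdirected among the three enol oxygens and two ring carbons. The fallback brings the acetyl group in by cross-coupling before hydrolysis, setting out from dienone 17 and coming back at 20. NIS in MeCN at 0 °C iodinates C2 of the vinylogous ester to give the 2-iodo dienone F5. Stille coupling with tributyl(1-ethoxyvinyl)stannane (Pd(PPh3)4, toluene, 90 °C) gives the 2-(1-ethoxyvinyl) dienone F6. 2 M HCl in THF then hydrolyses all three enol ethers to 20, replacing steps 8 and 9.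

**Further compounds**

F1 | step 7 | acetylfilicinic acid (2-acetyl-3,5-dihydroxy-4,4-dimethylcyclohexa-2,5-dien-1-one) | CC(=O)C1=C(O)C(C)(C)C(O)=CC1=O
F2 | step 5 | 3-ethoxy-4,4-dimethylcyclobut-2-en-1-one | CCOC1=CC(=O)C1(C)C
F3 | step 5 | 2-bromo-3-ethoxy-4,4-dimethylcyclobut-2-en-1-one | CCOC1=C(Br)C(=O)C1(C)C
F4 | step 5 | [3-acetyl-2,4-bis(benzyloxy)-6-methoxyphenyl]methylzinc bromide | COc1cc(OCc2ccccc2)c(C(C)=O)c(OCc2ccccc2)c1C[Zn]Br
F5 | step 9 | 4-[[3-acetyl-2,4-bis(benzyloxy)-6-methoxyphenyl]methyl]-3,5-diethoxy-2-iodo-6,6-dimethylcyclohexa-2,4-dien-1-one | COc1cc(OCc2ccccc2)c(C(C)=O)c(OCc2ccccc2)c1CC1=C(OCC)C(C)(C)C(=O)C(I)=C1OCC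
F6 | step 9 | 4-[[3-acetyl-2,4-bis(benzyloxy)-6-methoxyphenyl]methyl]-3,5-diethoxy-2-(1-ethoxyethenyl)-6,6-dimethylcyclohexa-2,4-dien-1-one | COc1cc(OCc2ccccc2)c(C(C)=O)c(OCc2ccccc2)c1CC1=C(OCC)C(C)(C)C(=O)C(C(=C)OCC)=C1OCC
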